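## Retrosynthetic overview

1. Target 20 comes from its bis(benzyl ether) 19 by hydrogenolysis of the two ring B benzyl ethers.
2. The strategy rests on ring A of 19 (C1 propanoyl, C2 OH, C3 methyl, C4 OH, C5 CH2 bridge, C6 OH). It is the Claisen-folded form of the open-chain methyl 3,5,7-trioxononanoate 17, whose C2 carries the ring B benzyl group and whose C4 carries the methyl. Chain C6 closes onto ester carbon C1, which makes the ring A bond between the propanoyl-bearing carbon and the hydroxyl carbon next to the bridge. Ring A is the only ring formed; ring B is carried in from 2-methylphloroglucinol.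
3. 17 is assembled at chain bond C3–C4 from the malonyl chloride half-ester 12 and the bis(silyl enol ether) 15 of heptane-3,5-dione. This acylation is neutral, so no strong base meets the ring B aryl ketone. No nitrogen-based diketone mask is used, because an enaminone set free next to the C3 ketone would close to a 4-pyridone.
4. 12 comes from aldehyde 7 by reductive alkylation of Meldrum's acid and methanolysis; 7 comes from 2-methylphloroglucinol by propanoylation, para-O-methylation, formylation and benzylation.

Key step: step 11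

Remark on the chemistry: 11, 12, 16, 17 and 18 are handled as racemates or mixtures of diastereomers and keto–enol tautomers, and 14 and 15 as mixtures of double-bond isomers. All of this is erased when ring A aromatises, and the target has no stereocentre. 2,4,6-Trimethoxytoluene and 4-hydroxy-5,6-dimethyl-2H-pyran-2-one, used only in fallbacks, are assumed to be purchasable.

## Route

Step 1
Reactants: 1 2-methylphloroglucinol; 2 propanoyl chloride
Product: 3 1-(2,4,6-trihydroxy-3-methylphenyl)propan-1-one
Conditions: AlCl3 (3.5 equiv), PhNO2/CH2Cl2, 0 °C to 45 °C; then ice/1 M HCl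
Reagents that add atoms: none
Why: Friedel–Crafts acylation at one of the two equivalent free ring carbons of the electron-rich arene should stop at the mono-ketone, because the acyl group deactivates the ring towards a second acylation.

Step 2
Reactants: 3 1-(2,4,6-trihydroxy-3-methylphenyl)propan-1-one
Product: 4 1-(2,6-dihydroxy-4-methoxy-3-methylphenyl)propan-1-one
Conditions: Me2SO4 (1.0 equiv), K2CO3 (1.05 equiv), acetone, rt to 50 °C
Reagents that add atoms: dimethyl sulfate COS(=O)(=O)OC
Why: Williamson O-methylation with one equivalent of reagent should take the hydroxyl para to the ketone, which is the most acidic and the only one not held in a hydrogen bond to the carbonyl.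

Step 3
Reactants: 4 1-(2,6-dihydroxy-4-methoxy-3-methylphenyl)propan-1-one
Product: 6 2,4-dihydroxy-6-methoxy-5-methyl-3-propanoylbenzaldehyde, via chloro(methoxy)methyl arene 5 (not isolated)
Conditions: Cl2CHOMe (1.5 equiv), TiCl4 (3 equiv), CH2Cl2, −10 °C to 0 °C; then 1 M HCl, rt
Reagents that add atoms: dichloromethyl methyl ether COC(Cl)Cl; water O
Why: Rieche formylation should attack the only free ring carbon, ortho to a titanium-bound phenoxide; a Vilsmeier reagent is avoided because it would attack the α-CH2 of the ortho-hydroxy ketone and form a chromone.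

Step 4
Reactants: 6 2,4-dihydroxy-6-methoxy-5-methyl-3-propanoylbenzaldehyde
Product: 7 2,4-bis(benzyloxy)-6-methoxy-5-methyl-3-propanoylbenzaldehyde
Conditions: BnBr (2.5 equiv), K2CO3 (3 equiv), DMF, 60 °C
Reagents that add atoms: benzyl bromide BrCc1ccccc1
Why: Williamson etherification in warm DMF should alkylate both carbonyl-chelated phenols on oxygen, since the ring has no free carbon left for C-alkylation.

Step 5
Reactants: 7 2,4-bis(benzyloxy)-6-methoxy-5-methyl-3-propanoylbenzaldehyde; 8 Meldrum's acid
Product: 10 5-{[2,4-bis(benzyloxy)-6-methoxy-5-methyl-3-propanoylphenyl]methyl}-2,2-dimethyl-1,3-dioxane-4,6-dione, via arylidene Meldrum's acid 9 (not isolated)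
Conditions: Hantzsch ester (diethyl 2,6-dimethyl-1,4-dihydropyridine-3,5-dicarboxylate, 1.1 equiv), L-proline (20 mol%), EtOH, rt
Reagents that add atoms: none
Why: Knoevenagel condensation followed by conjugate transfer hydrogenation (organocatalytic reductive alkylation) should give the mono-benzylated Meldrum's acid, because the Hantzsch ester reduces only the doubly activated alkene and leaves the aryl ketone and benzyl ethers alone.

Step 6
Reactants: 10 5-{[2,4-bis(benzyloxy)-6-methoxy-5-methyl-3-propanoylphenyl]methyl}-2,2-dimethyl-1,3-dioxane-4,6-dione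
Product: 11 2-{[2,4-bis(benzyloxy)-6-methoxy-5-methyl-3-propanoylphenyl]methyl}-3-methoxy-3-oxopropanoic acid (racemic)
Conditions: MeOH, reflux
Reagents that add atoms: methanol CO
Why: Alcoholysis of the Meldrum's acid ring with loss of acetone should stop at the malonic half-ester, since the free acid neither esterifies nor decarboxylates at 65 °C.

Step 7
Reactants: 11 2-{[2,4-bis(benzyloxy)-6-methoxy-5-methyl-3-propanoylphenyl]methyl}-3-methoxy-3-oxopropanoic acid
Product: 12 methyl 2-{[2,4-bis(benzyloxy)-6-methoxy-5-methyl-3-propanoylphenyl]methyl}-3-chloro-3-oxopropanoate (racemic, used crude)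
Conditions: (COCl)2 (1.5 equiv), DMF (cat.), CH2Cl2, 0 °C to rt; evaporate with toluene
Reagents that add atoms: oxalyl chloride O=C(Cl)C(=O)Cl
Why: Acid chloride formation through the catalytic chloroiminium species is neutral and should leave the methyl ester, the aryl ketone and the benzyl ethers untouched.

Step 8
Reactants: 13 heptane-3,5-dione
Product: 14 5-(trimethylsilyloxy)hept-4-en-3-one
Conditions: Me3SiCl (1.5 equiv), Et3N (1.5 equiv), pentane, rt
Reagents that add atoms: chlorotrimethylsilane C[Si](C)(C)Cl
Why: O-silylation of the enol of the symmetrical β-diketone can give only one constitutional isomer.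

Step 9
Reactants: 14 5-(trimethylsilyloxy)hept-4-en-3-one
Product: 15 3,5-bis(trimethylsilyloxy)hepta-2,4-diene
Conditions: LiN(i-Pr)2 (1.2 equiv), THF, −78 °C; Me3SiCl (1.5 equiv), −78 °C to rt
Reagents that add atoms: chlorotrimethylsilane C[Si](C)(C)Cl
Why: Kinetic α′-deprotonation of the enone at the ethyl ketone CH2 and O-silylation should give the 1,3-bis(silyl enol ether), the neutral equivalent of the diketone dianion.

Step 10
Reactants: 12 methyl 2-{[2,4-bis(benzyloxy)-6-methoxy-5-methyl-3-propanoylphenyl]methyl}-3-chloro-3-oxopropanoate; 15 3,5-bis(trimethylsilyloxy)hepta-2,4-diene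
Product: 17 methyl 2-{[2,4-bis(benzyloxy)-6-methoxy-5-methyl-3-propanoylphenyl]methyl}-4-methyl-3,5,7-trioxononanoate (mixture of diastereomers and enol forms), via silyl enol ether 16 (not isolated)
Conditions: 15 (1.8 equiv), CH2Cl2, −78 °C to rt; then 1 M HCl, 0 °C; rapid chromatography
Reagents that add atoms: none
Why: In this vinylogous Mukaiyama-type C-acylation the terminal carbon of the 1,3-bis(silyl enol ether) should attack the acid chloride with loss of Me3SiCl, and the remaining enol ether is hydrolysed on work-up; no base is present, so the malonyl C–H, the ester and the ring B ketone are not engaged.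

Step 11
Reactants: 17 methyl 2-{[2,4-bis(benzyloxy)-6-methoxy-5-methyl-3-propanoylphenyl]methyl}-4-methyl-3,5,7-trioxononanoate
Product: 19 1-[3-{[2,4-bis(benzyloxy)-6-methoxy-5-methyl-3-propanoylphenyl]methyl}-2,4,6-trihydroxy-5-methylphenyl]propan-1-one, via cyclohexanetrione tautomer 18 (not isolated)
Conditions: Mg(OMe)2 (5 equiv, from Mg in MeOH), MeOH, reflux; then cold 1 M HCl
Reagents that add atoms: none
Why: Mg(OMe)2 deprotonates the C6 methylene between the C5 and C7 ketones and holds the chain as a magnesium chelate; the diketone carbanion adds to the C1 ester carbonyl and methoxide is expelled, which forms the C1–C6 bond of ring A (propanoyl-bearing carbon to the hydroxyl carbon next to the bridge). The closest known reaction is the base-mediated Claisen (Dieckmann-type) cyclisation of 3,5,7-triketo esters to acylphloroglucinols, the laboratory version of polyketide folding. Ring A closes in a 6-exo-trig mode (enolexo, through the C6=C7 enolate), and the cyclohexane-1,3,5-trione 18 should enolise at once to the phloroglucinol, which makes the closure irreversible; the C2 and C4 stereocentres of 17 disappear and no new one is formed. The selectivity needed is Claisen over aldol folding: attack of C2 on the C7 ketone gives a ring with a quaternary carbon that cannot dehydrate to an arene and reverts, the other aldol fold (C8 onto C3) needs the unactivated ethyl ketone α-CH2 deprotonated, which Mg(OMe)2 in MeOH should not do appreciably, and lactonisation to the 4-hydroxy-2-pyrone is reversed by methoxide. The ring B phenols stay benzylated so that no ring B phenoxide can trigger base-induced scrambling of the new diarylmethane bridge.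

Step 12
Reactants: 19 1-[3-{[2,4-bis(benzyloxy)-6-methoxy-5-methyl-3-propanoylphenyl]methyl}-2,4,6-trihydroxy-5-methylphenyl]propan-1-one
Product: 20 1-[3-{[2,4-dihydroxy-6-methoxy-5-methyl-3-propanoylphenyl]methyl}-2,4,6-trihydroxy-5-methylphenyl]propan-1-one (target)
Conditions: H2 (1 atm), 10% Pd/C, EtOAc, rt
Reagents that add atoms: none
Why: Hydrogenolysis of the two benzyl ethers over Pd/C is neutral, so the base-sensitive methylene-bridged bis-phloroglucinol never meets base, and the hydrogen-bonded aryl ketones and the diarylmethane bridge should not be reduced at 1 atm.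

## Compound list

1 | 2-methylphloroglucinol | Cc1c(O)cc(O)cc1O | starting material
2 | propanoyl chloride | CCC(Cl)=O | starting material
3 | 1-(2,4,6-trihydroxy-3-methylphenyl)propan-1-one | CCC(=O)c1c(O)cc(O)c(C)c1O | intermediate
4 | 1-(2,6-dihydroxy-4-methoxy-3-methylphenyl)propan-1-one | CCC(=O)c1c(O)cc(OC)c(C)c1O | intermediate
5 | 1-{3-[chloro(methoxy)methyl]-2,6-dihydroxy-4-methoxy-5-methylphenyl}propan-1-one (as its titanium complex, not isolated) | COC(Cl)c1c(O)c(C(=O)CC)c(O)c(C)c1OC | intermediate
6 | 2,4-dihydroxy-6-methoxy-5-methyl-3-propanoylbenzaldehyde | O=Cc1c(O)c(C(=O)CC)c(O)c(C)c1OC | intermediate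
7 | 2,4-bis(benzyloxy)-6-methoxy-5-methyl-3-propanoylbenzaldehyde | O=Cc1c(OCc2ccccc2)c(C(=O)CC)c(OCc2ccccc2)c(C)c1OC | intermediate
8 | Meldrum's acid (2,2-dimethyl-1,3-dioxane-4,6-dione) | CC1(C)OC(=O)CC(=O)O1 | starting material
9 | 5-{[2,4-bis(benzyloxy)-6-methoxy-5-methyl-3-propanoylphenyl]methylidene}-2,2-dimethyl-1,3-dioxane-4,6-dione (not isolated) | CC1(C)OC(=O)C(=Cc2c(OCc3ccccc3)c(C(=O)CC)c(OCc3ccccc3)c(C)c2OC)C(=O)O1 | intermediate
10 | 5-{[2,4-bis(benzyloxy)-6-methoxy-5-methyl-3-propanoylphenyl]methyl}-2,2-dimethyl-1,3-dioxane-4,6-dione | CC1(C)OC(=O)C(Cc2c(OCc3ccccc3)c(C(=O)CC)c(OCc3ccccc3)c(C)c2OC)C(=O)O1 | intermediate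
11 | 2-{[2,4-bis(benzyloxy)-6-methoxy-5-methyl-3-propanoylphenyl]methyl}-3-methoxy-3-oxopropanoic acid (racemic) | COC(=O)C(Cc1c(OCc2ccccc2)c(C(=O)CC)c(OCc2ccccc2)c(C)c1OC)C(=O)O | intermediate
12 | methyl 2-{[2,4-bis(benzyloxy)-6-methoxy-5-methyl-3-propanoylphenyl]methyl}-3-chloro-3-oxopropanoate (racemic) | COC(=O)C(Cc1c(OCc2ccccc2)c(C(=O)CC)c(OCc2ccccc2)c(C)c1OC)C(Cl)=O | intermediate
13 | heptane-3,5-dione | CCC(=O)CC(=O)CC | starting material
14 | 5-(trimethylsilyloxy)hept-4-en-3-one (double-bond geometry not controlled) | CCC(=O)C=C(CC)O[Si](C)(C)C | intermediate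
15 | 3,5-bis(trimethylsilyloxy)hepta-2,4-diene (mixture of double-bond isomers) | CC=C(O[Si](C)(C)C)C=C(CC)O[Si](C)(C)C | intermediate
16 | methyl 2-{[2,4-bis(benzyloxy)-6-methoxy-5-methyl-3-propanoylphenyl]methyl}-4-methyl-3,5-dioxo-7-(trimethylsilyloxy)non-6-enoate (not isolated) | CCC(O[Si](C)(C)C)=CC(=O)C(C)C(=O)C(Cc1c(OCc2ccccc2)c(C(=O)CC)c(OCc2ccccc2)c(C)c1OC)C(=O)OC | intermediate
17 | methyl 2-{[2,4-bis(benzyloxy)-6-methoxy-5-methyl-3-propanoylphenyl]methyl}-4-methyl-3,5,7-trioxononanoate (diastereomers and enol forms) | CCC(=O)CC(=O)C(C)C(=O)C(Cc1c(OCc2ccccc2)c(C(=O)CC)c(OCc2ccccc2)c(C)c1OC)C(=O)OC | intermediate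
18 | 2-{[2,4-bis(benzyloxy)-6-methoxy-5-methyl-3-propanoylphenyl]methyl}-4-methyl-6-propanoylcyclohexane-1,3,5-trione (not isolated) | CCC(=O)C1C(=O)C(C)C(=O)C(Cc2c(OCc3ccccc3)c(C(=O)CC)c(OCc3ccccc3)c(C)c2OC)C1=O | intermediate
19 | 1-[3-{[2,4-bis(benzyloxy)-6-methoxy-5-methyl-3-propanoylphenyl]methyl}-2,4,6-trihydroxy-5-methylphenyl]propan-1-one | CCC(=O)c1c(O)c(C)c(O)c(Cc2c(OCc3ccccc3)c(C(=O)CC)c(OCc3ccccc3)c(C)c2OC)c1O | intermediate
20 | 1-[3-{[2,4-dihydroxy-6-methoxy-5-methyl-3-propanoylphenyl]methyl}-2,4,6-trihydroxy-5-methylphenyl]propan-1-one | CCC(=O)c1c(O)c(C)c(O)c(Cc2c(O)c(C(=O)CC)c(O)c(C)c2OC)c1O | target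

## Step count

Total steps: 12. Longest linear sequence: 10 steps (steps 1–7, 10, 11, 12); the diene branch (steps 8–9) joins at step 10.

## Steps most likely to fail

**Step 11 (key Claisen closure).** The polyketone chain may be cut by retro-Claisen attack of methoxide, or may rest as the lactone or as aldol adducts without aromatising. The fallback makes the bridge by Friedel–Crafts benzylation instead. It sets out from aldehyde 7, which is reduced with NaBH4 (MeOH/THF, 0 °C; the hindered aryl ketone should be spared) to 1-[2,6-bis(benzyloxy)-3-(hydroxymethyl)-4-methoxy-5-methylphenyl]propan-1-one F1. F1 is ionised with BF3·OEt2 in dioxane (0 °C to rt) in the presence of acylphloroglucinol 3. The only free ring carbon of 3 should capture the benzylic cation, which is stabilised by two ortho and one para alkoxy groups. This gives 19, where the route is rejoined before step 12.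

**Step 10 (C-acylation of the bis(silyl enol ether)).** The branched acid chloride may acylate on oxygen or at the central carbon of the diene, or traces of HCl may protodesilylate 15 before it reacts. The fallback masks the keto ester as a 2-pyrone and attaches ring B last.
- 4-Hydroxy-5,6-dimethyl-2H-pyran-2-one (CC1=C(C)C(O)=CC(=O)O1) is converted with LiN(i-Pr)2 (2.5 equiv, THF, −78 °C) into its dianion, which is acylated at the 6-methyl group with N-methoxy-N-methylpropanamide (CCC(=O)N(C)OC) to give 4-hydroxy-5-methyl-6-(2-oxobutyl)-2H-pyran-2-one F2.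
- Reductive alkylation of F2 at its nucleophilic C3 with aldehyde 7 and the Hantzsch ester (L-proline, EtOH, rt) should give 3-{[2,4-bis(benzyloxy)-6-methoxy-5-methyl-3-propanoylphenyl]methyl}-4-hydroxy-5-methyl-6-(2-oxobutyl)-2H-pyran-2-one F3.
- Heating F3 with Mg(OMe)2 in MeOH should open the lactone to 17 in the flask. The route is rejoined at 17, which under these conditions of step 11 goes on to 19 without isolation.

**Step 2 (mono-O-methylation).** Methylation may occur at an ortho hydroxyl or twice. The fallback reverses the logic and removes methyl groups instead. It sets out from 2,4,6-trimethoxytoluene (Cc1c(OC)cc(OC)cc1OC), which is acylated with propanoyl chloride 2 and AlCl3 (CH2Cl2, 0 °C) to 1-(2,4,6-trimethoxy-3-methylphenyl)propan-1-one F4. Excess AlCl3 in PhCl at 80 °C should then cleave, through chelation to the ketone, only the two methyl ethers ortho to the carbonyl. This gives 4, where the route is rejoined before step 3.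

## Further compounds

F1 | step 11 | 1-[2,6-bis(benzyloxy)-3-(hydroxymethyl)-4-methoxy-5-methylphenyl]propan-1-one | OCc1c(OCc2ccccc2)c(C(=O)CC)c(OCc2ccccc2)c(C)c1OC
F2 | step 10 | 4-hydroxy-5-methyl-6-(2-oxobutyl)-2H-pyran-2-one | CCC(=O)CC1=C(C)C(O)=CC(=O)O1
F3 | step 10 | 3-{[2,4-bis(benzyloxy)-6-methoxy-5-methyl-3-propanoylphenyl]methyl}-4-hydroxy-5-methyl-6-(2-oxobutyl)-2H-pyran-2-one | CCC(=O)CC1=C(C)C(O)=C(Cc2c(OCc3ccccc3)c(C(=O)CC)c(OCc3ccccc3)c(C)c2OC)C(=O)O1
F4 | step 2 | 1-(2,4,6-trimethoxy-3-methylphenyl)propan-1-one | CCC(=O)c1c(OC)cc(OC)c(C)c1OC
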